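The α-alkyl butenolide (ring C13, C14, C15, O, C16) is closed at C14–C15. C14 is the β-carbon of the C13=C14–C16(=O) enoate and C15 an acyloxymethyl carbon, so the open form is a chloromethyl 2-alkylacrylate. A triazolylidene adds to its terminal CH2, tautomerises to an ene-1,1-diamine, C14 displaces chloride at C15 (5-exo-tet) and the carbene leaves, restoring C13=C14: one operation gives the 2(5H)-furanone. The precursor comes from larixol acylated at O6: both alkenes are cleaved to an 8,13-diketone, both ketones become enol triflates, one double carbonylation installs C17 and C16, and the ring chloromethyl ester, expected to resist the carbene, is unmasked last.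

Key step: step 6

Remark: labdane numbering is used (lactone: C13 α-carbon, C14 ring CH, C15 OCH2, C16 C=O; C17 ring carboxyl), and (+)-larixol is taken as a purchasable natural labdane diol with 13S configuration.

Step 1
Reactants: 1 (+)-larixol [labda-8(17),14-diene-6α,13(S)-diol; 5α-H, 9α-H, 10β-CH3]; 2 (R)-2-methylbutanoic acid
Product: 3 larixol 6-O-[(R)-2-methylbutanoate] (6α-ester, 13-OH free)
Conditions: DCC, DMAP (0.2 equiv), CH2Cl2, 0 °C → rt
Reagents that add atoms: none
Why: Steglich esterification: only the secondary equatorial 6α-hydroxyl is acylated because the tertiary allylic 13-hydroxyl is too hindered, and carbodiimide activation with little DMAP at 0 °C avoids the ketene pathway that would erode the α-stereocentre of the acid, so C6 and the acyl stereocentre are both carried over unchanged.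

Step 2
Reactants: 3 larixol 6-O-[(R)-2-methylbutanoate]
Product: 5 6α-[(R)-2-methylbutanoyloxy]-14,15,17-trinorlabdane-8,13-dione, via 8-oxo-13-hydroxy-14-aldehyde 4 (not isolated)
Conditions: O3, CH2Cl2/MeOH, −78 °C; Me2S, −78 °C → rt; then NaIO4, THF/H2O, rt
Reagents that add atoms: ozone, [O-][O+]=O
Why: Ozonolysis with reductive work-up cleaves the 8(17)-methylene to the C8 ketone and the vinyl group to the C13 α-hydroxy aldehyde, and periodate then cleaves that α-hydroxy aldehyde (glycol-type cleavage of its hydrate) to the methyl ketone, the neutral conditions sparing the pseudo-equatorial β-acyloxy ketone and leaving C9 in its more stable side-chain-equatorial configuration.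

Step 3
Reactants: 5 the 8,13-diketone
Product: 6 bis(enol triflate): ring C7=C8–OTf and side chain CH2=C(OTf)– at C13 (the former C16 methyl is now the exo-methylene, the future C14)
Conditions: KHMDS (2.3 equiv), THF, −78 °C (5 added to the base); PhNTf2 (2.5 equiv), −78 → −30 °C
Reagents that add atoms: N-phenylbis(trifluoromethanesulfonimide), O=S(=O)(N(c1ccccc1)S(=O)(=O)C(F)(F)F)C(F)(F)F
Why: Kinetic enolate formation and O-sulfonylation (enol triflate synthesis): the hindered amide base removes a proton from the CH3 of the methyl ketone and from C7 of the ring ketone in preference to the tertiary C9–H, addition of the diketone to excess base at −78 °C should outrun the aldol between the two carbonyls, and the pseudo-equatorial 6α-acyloxy group lies near the nodal plane of the C7=C8 enolate so that E1cB loss is slow before PhNTf2 traps both enolates.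

Step 4
Reactants: 6 the bis(enol triflate)
Product: 7 diacid: ring C7=C8–CO2H (C17) and side-chain 2-substituted acrylic acid CH2=C(CO2H)– (C14 methylene, C16 carboxyl)
Conditions: Pd(OAc)2 (10 mol %), dppf, CO (1 atm), H2O, i-Pr2NEt, DMF, 60 °C
Reagents that add atoms: carbon monoxide, [C-]#[O+]; water, O
Why: Palladium-catalysed hydroxycarbonylation of enol triflates (oxidative addition, CO insertion, hydrolysis of the acyl-palladium) converts both C–OTf bonds into CO2H with the alkenes held in place, CO insertion under a CO atmosphere being faster than ionisation of the hindered allylic C6 ester by Pd(0).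

Step 5
Reactants: 7 the diacid
Product: 8 bis(chloromethyl) ester (ring CO2CH2Cl and side-chain CH2=C(R)CO2CH2Cl)
Conditions: ClCH2OSO2Cl (2.6 equiv), NaHCO3, n-Bu4NHSO4 (cat.), CH2Cl2/H2O, rt
Reagents that add atoms: chloromethyl chlorosulfate, ClCOS(Cl)(=O)=O
Why: Phase-transfer O-alkylation of both carboxylates with chloromethyl chlorosulfate (SN2 at CH2 with chlorosulfate as the leaving group) is the standard entry to chloromethyl esters and does not touch the C6 ester or the alkenes.

Step 6
Reactants: 8 the bis(chloromethyl) ester
Product: 9 butenolide (3-substituted furan-2(5H)-one on the C9 side chain) still carrying the ring chloromethyl ester at C17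
Conditions: 1,3,4-triphenyl-1,2,4-triazol-5-ylidene (20 mol %), K3PO4, DME, 80 °C, 0.02 M
Reagents that add atoms: none
Why: The triazolylidene adds reversibly to the unhindered terminal carbon C14 of the 2-alkylacrylate, a proton shift turns the zwitterion into an ene-1,1-diamine whose C14 is nucleophilic, C14 displaces chloride from the O–CH2Cl carbon C15, and phosphate removes the C13–H so that the azolium leaves by E1cB and C13=C14 is restored. The closest known reaction type is the NHC-catalysed umpolung β-alkylation of Michael acceptors, in which α,β-unsaturated esters carrying a pendant primary halide or sulfonate are alkylated intramolecularly at the β-carbon under comparable conditions (triazolylidene, K3PO4, ethereal solvent, 80 °C); new here are the tether, which runs through the ester oxygen, and the electrophile, an acyloxymethyl chloride of SN2 reactivity similar to a primary bromide. The butenolide ring (C13, C14, C15, O, C16) closes in a 5-exo-tet mode with the nucleophilic C14=C(azolium) bond exocyclic to the new ring. No stereocentre is formed. The step needs chemoselectivity between two chloromethyl enoates and cyclisation over tail-to-tail dimerisation: the ring enoate is trisubstituted, with a hindered β-carbon C7 next to the C6 ester, and should not be attacked at a useful rate, while high dilution suppresses the bimolecular path. It also needs the s-trans rotamer of the ester, which the persistent carbene adduct can reach at 80 °C.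

Step 7
Reactants: 9 the butenolide chloromethyl ester
Product: 10 target, 6α-[(R)-2-methylbutanoyloxy]labda-7,13-dien-16,15-olid-17-oic acid (CNP0150853.1)
Conditions: NaI (0.2 equiv), NaHCO3, acetone/H2O 4:1, 40 °C; aq KHSO4 work-up
Reagents that add atoms: none
Why: Iodide-catalysed solvolysis at the acylal carbon (Finkelstein exchange, substitution by water, collapse of the hydroxymethyl ester to acid and formaldehyde) cleaves the chloromethyl ester at its CH2 and not at a carbonyl group, so the butenolide, the C6 ester and every stereocentre survive the bicarbonate medium.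

Compound list
1 | (+)-larixol, labda-8(17),14-diene-6α,13(S)-diol | O[C@H]1CC(=C)[C@H](CC[C@](C)(O)C=C)[C@@]2(C)CCCC(C)(C)[C@H]12 | starting material
2 | (R)-2-methylbutanoic acid | CC[C@@H](C)C(O)=O | starting material
3 | larixol 6-O-[(R)-2-methylbutanoate] | CC[C@@H](C)C(=O)O[C@H]1CC(=C)[C@H](CC[C@](C)(O)C=C)[C@@]2(C)CCCC(C)(C)[C@H]12 | intermediate
4 | 8-oxo-13-hydroxy-14-aldehyde (6α-ester, 15,17-dinor) | CC[C@@H](C)C(=O)O[C@H]1CC(=O)[C@H](CC[C@](C)(O)C=O)[C@@]2(C)CCCC(C)(C)[C@H]12 | intermediate (not isolated)
5 | 6α-[(R)-2-methylbutanoyloxy]-14,15,17-trinorlabdane-8,13-dione | CC[C@@H](C)C(=O)O[C@H]1CC(=O)[C@H](CCC(C)=O)[C@@]2(C)CCCC(C)(C)[C@H]12 | intermediate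
6 | bis(enol triflate), C7=C8–OTf and CH2=C13–OTf | CC[C@@H](C)C(=O)O[C@H]1C=C(OS(=O)(=O)C(F)(F)F)[C@H](CCC(=C)OS(=O)(=O)C(F)(F)F)[C@@]2(C)CCCC(C)(C)[C@H]12 | intermediate
7 | diacid, ring 7-ene-8-carboxylic acid and side-chain 2-substituted acrylic acid | CC[C@@H](C)C(=O)O[C@H]1C=C(C(=O)O)[C@H](CCC(=C)C(=O)O)[C@@]2(C)CCCC(C)(C)[C@H]12 | intermediate
8 | bis(chloromethyl) ester of 7 | CC[C@@H](C)C(=O)O[C@H]1C=C(C(=O)OCCl)[C@H](CCC(=C)C(=O)OCCl)[C@@]2(C)CCCC(C)(C)[C@H]12 | intermediate
9 | butenolide with ring chloromethyl ester | CC[C@@H](C)C(=O)O[C@H]1C=C(C(=O)OCCl)[C@H](CCC2=CCOC2=O)[C@@]2(C)CCCC(C)(C)[C@H]12 | intermediate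
10 | target CNP0150853.1 | CC[C@@H](C)C(=O)O[C@H]1C=C(C(=O)O)[C@H](CCC2=CCOC2=O)[C@@]2(C)CCCC(C)(C)[C@H]12 | target

Total step count: 7. Longest linear sequence: 7 steps (from 1).

Steps most likely to fail

Step 6. The free carbene or the phosphate may be alkylated by a chloromethyl ester before the cycle turns over, the umpoled acrylate may add to a second acrylate (tail-to-tail dimerisation), or the ring enoate may be drawn into the same cyclisation. The fallback sets out from diacid 7 and comes back at target 10; it closes the lactone through a different bond (C13=C14, by metathesis) and so gives up the C14–C15 closure. Diacid 7 is alkylated with allyl bromide and K2CO3 in DMF to the bis(allyl) ester F1. The second-generation ruthenium benzylidene metathesis catalyst (toluene, 80 °C) should then close only the allyl 2-alkylacrylate, with loss of ethene, to the butenolide allyl ester F2; the ring allyl ester has no alkene it could close onto without opening ring B. Pd(PPh3)4 and morpholine remove the remaining allyl ester to give 10.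

Step 3. The first enolate may attack the other ketone (aldol between C16 and C8) before the second deprotonation, the C6 ester may be lost by E1cB or shift to the enolate oxygen, and excess base may epimerise the 2-methylbutanoate. The fallback sets out from 3 and comes back at 6, making the two triflates one at a time. KMnO4/MgSO4 in acetone degrades only the vinyl carbinol of 3 to the methyl ketone F3, and KHMDS/PhNTf2 converts it into the side-chain enol triflate F4 while no second carbonyl is present. Ozone (CH2Cl2, −78 °C, then Me2S) cleaves the electron-rich 8(17)-methylene and spares the electron-poor triflate alkene, giving the 8-ketone F5. A second KHMDS/PhNTf2 treatment enolises C8 towards C7 and gives 6.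

Step 7. Hydrolysis may take place at carbonyl groups instead of the CH2 (opening of the butenolide, loss of the C6 ester), or exchange at the hindered ring ester may stall. The fallback sets out from 9 and comes back at 10. NaN3 in DMF displaces chloride to give the azidomethyl ester F6. Staudinger reduction (PPh3, THF/H2O) then gives the aminomethyl ester, which should collapse to 10 with loss of nitrogen, formaldehyde and ammonia.

Further compounds
F1 | step 6 | bis(allyl) ester of diacid 7 | CC[C@@H](C)C(=O)O[C@H]1C=C(C(=O)OCC=C)[C@H](CCC(=C)C(=O)OCC=C)[C@@]2(C)CCCC(C)(C)[C@H]12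
F2 | step 6 | butenolide with ring allyl ester | CC[C@@H](C)C(=O)O[C@H]1C=C(C(=O)OCC=C)[C@H](CCC2=CCOC2=O)[C@@]2(C)CCCC(C)(C)[C@H]12
F3 | step 3 | 6α-[(R)-2-methylbutanoyloxy]-14,15-dinorlabd-8(17)-en-13-one | CC[C@@H](C)C(=O)O[C@H]1CC(=C)[C@H](CCC(C)=O)[C@@]2(C)CCCC(C)(C)[C@H]12
F4 | step 3 | side-chain enol triflate with 8(17)-methylene | CC[C@@H](C)C(=O)O[C@H]1CC(=C)[C@H](CCC(=C)OS(=O)(=O)C(F)(F)F)[C@@]2(C)CCCC(C)(C)[C@H]12
F5 | step 3 | 8-ketone with side-chain enol triflate | CC[C@@H](C)C(=O)O[C@H]1CC(=O)[C@H](CCC(=C)OS(=O)(=O)C(F)(F)F)[C@@]2(C)CCCC(C)(C)[C@H]12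
F6 | step 7 | butenolide with ring azidomethyl ester | CC[C@@H](C)C(=O)O[C@H]1C=C(C(=O)OCN=[N+]=[N-])[C@H](CCC2=CCOC2=O)[C@@]2(C)CCCC(C)(C)[C@H]12
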